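In 80 s each flask below turns E and X into E.X, which crystallises as Q, while X also decays to G.

    2 E ⇌ E2, settled at all times (K1 = 29 M⁻¹)
    E + X → E.X (k2 = 10.3 M⁻¹ s⁻¹)
    Q ⇌ E.X, rate k3*(cs3 - [E.X]) while solid is left; crystals form when [E.X] > cs3 (cs3 = 0.62 mM, k3 = 0.447 s⁻¹)
    X → G (k4 = 0.0219 s⁻¹)

| flask | E | X | time | remark |
|---|---|---|---|---|
| Friday's | 32 mM | 38.4 mM (fed, over 15 s) | 80 s | all else is in the flask from the start; the feed brings no volume worth counting |
| Monday's | 32 mM | 38.4 mM | 80 s | everything together at the start |
| Sunday's | 32 mM | 38.4 mM (in portions, 2, over 1.0 min) | 80 s | first portion at the start, last at 1.0 min |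
| Wednesday's | 32 mM | 38.4 mM (fed, over 1.0 min) | 80 s | all else is in the flask from the start; the feed brings no volume worth counting |
| Saturday's | 32 mM (fed, over 1.0 min) | 38.4 mM | 80 s | all else is in the flask from the start; the feed brings no volume worth counting |

- in percentages every species weighs as the E in it: one E2 counts as two
- for E.X the Q are counted in
- where a step has two of a species, its rate is k times that concentration squared, and two are used at each turn
- as a solid, counted per litre of solution: Q
- run time (Friday's): 80 s

- the flask with the highest amount of E2, in percent of the E charged ("all alike" if they lie within 1.5 percentage points) (Friday's / Monday's / Sunday's / Wednesday's / Saturday's / all alike)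
- final E2, as a percentage of the E charged, in Friday's
- final E2, as a percentage of the E charged, in Monday's
- final E2, as a percentage of the E charged, in Sunday's
- final E2, as a percentage of the E charged, in Wednesday's
- final E2, as a percentage of the E charged, in Saturday's

The first step is fast, so the concentration of E2 follows c_E squared, and unbound E of total T, counted as E, holds a free part c_E = (√(1 + 8·K·T) − 1)/(4·K), with K the balance constant 29 M⁻¹. The rest of T is E2.

So the question becomes how much T survives, and that turns on X, which is lost to E at k2·c_E and to G at k4. The two losses are equal at c_E = 2.13 mM. Monday's starts with free E at 16.4 mM, above that level, so X goes mainly to E there.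

Saturday's is different: E enters at the feed rate F = 0.533 mM s⁻¹. X takes E within 2.53 s, far shorter than the feed, so c_E starts near 1.35 mM, below the equal-loss level.

If each fed E is taken at once, c_X falls by the feed rate plus k4·c_X. In this reckoning it reaches zero at the run-out time, ln(1 + k4·C/F)/k4 = 43.2 s, where C is the charged 38.4 mM. The reckoning leaves the E fed after that unbound, so T = 8.95 mM, free E is 6.50 mM, and E2 is 7.66% of the charge. This reckoning commits to Saturday's as the answer to the first question.

The forecast also names Saturday's, but at 17%, higher than this reckoning, on the ground that “X is nearly gone before the feed ends”, and it gives 0.75%, 0.75%, 2.4% and 1.1% for Friday's, Monday's, Sunday's and Wednesday's.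

The simulation gives Saturday's at 12.5%, against 0.684%, 0.645%, 2.13% and 1.28% in the same order.

The passing of X into G turns the answer most: without it, the gap between Saturday's and Monday's shrinks from 12 percentage points to 0.14 points. X is the limiting reagent in Saturday's, down to 0.289% of its charge at 80.0 s. The run-out time credited E.X with 72.0% of the E, whereas Saturday's holds 61.5% at 80.0 s, so the reckoning left less E unbound than the flask has, and its E2 stands lower than the computed value.

In the neighbour of Saturday's charged with 9.6 mM of X, the run-out time is 15.2 s, which leaves T = 23.9 mM and E2 at 32.7%. The computed value for that flask is 36.6%.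

Its constants are assumed, and the outcome is calculated.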